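**Late flatness.** At late times Z in oak barely moves: 19.0% at 4.00 min, then 19.9% at 6.00 min. Alder, at 31 °C, stands at 20.3% by its last reading. A first estimate for oak at 10 min is therefore the last reading, 19.9%, with a scatter of 0.5 percentage points.

the same everywhere: J 0.37 M; G 0.333 M
- oak: temperature 25 °C; the very flask that is asked about, followed so far
- alder: temperature 31 °C; run made earlier
- flask: temperature 25 °C; time 10 min

| oak: time / min | oak: Z / % | alder: time / min | alder: Z / % |
|---|---|---|---|
| 0.500 | 7.7 | 0.500 | 11.3 |
| 1.50 | 14.7 | 1.50 | 19.8 |
| 3.00 | 18.4 | 3.00 | 20.3 |
| 4.00 | 19.0 | 4.00 | 20.8 |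
| 6.00 | 19.9 | 6.00 | 20.3 |

(each reading ± 0.5 percentage points)

- Tuesday's: at 10 min raise the temperature by 15 K, then wait 3.0 min
- Wednesday's: at 10 min take out 90% of the Z then present, then wait 3.0 min
- Sunday's: change nothing and wait 3.0 min more
- Saturday's: at 10 min add G, 50.0% of the amount charged, then wait 3.0 min

* Z, in percent of the J first charged, at 10 min
* the option that brings most further Z ("none" if no option brings more than 2 percentage points) (Tuesday's / Wednesday's / Sunday's / Saturday's / none)
* Z present, with what was taken out counted in, in percent of the J first charged, after Wednesday's
* Z present, with what was taken out counted in, in percent of the J first charged, after Sunday's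

- Z taken out counts as made
- reactions considered so far: J + 2 G -> E; Z <-> D; J + G -> Z
- additions bring no volume worth counting

**G budget.** Z is the small item, so the question is where the rest of G stands. The G budget is the G charged per J charged, in percent of the J charged, 90.0%, against which each Z or D is booked once and each E twice.

**First doubt.** Z at 19.9% leaves 70 points of the budget. If [G] stood at zero, E would hold 35.0% of the J, and the flat line would mean exhaustion. But a flat Z needs less than that: its making and its loss need only be equal. Z and D are linked on the list, and D is never read, so part of the budget may sit in D.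

**Second estimate.** The estimate here stays at 19.9%, leaning lower. Saturday's remains unproven, while Tuesday's and Wednesday's stay open, since heat or removal of Z may reach D.

**The forecast.** It gives 20.2% at 10 min, 20.3% after Sunday's and 20.3% after Wednesday's, and it names Saturday's as best. Its ground: “the plateau looks like exhaustion, not a temperature-shifted equilibrium”.

**The result.** The flask gives 17.9% at 10 min, 17.2% after Sunday's and 23.1% after Wednesday's. The best option is Tuesday's, with a gain of 8.3 points, while Saturday's gains 4.7 points.

    J + 2 G → E (k = 1.90 /M²/min, Ea = 59.0 kJ/mol)
    Z ⇌ D (K = 1.90, k = 0.180 /min, Ea = 75.0 kJ/mol, ΔH = −50.0 kJ/mol)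
    J + G → Z (k = 0.590 /M/min, Ea = 70.0 kJ/mol)
    (constants at 25 °C)

**Budget booked.** At 10.0 min the flask holds Z 17.9%, D 20.5% and E 20.4%, which books 79.2% of the 90.0%, and 12% of the G charge is free. The conversion of Z into D, both ways, is the largest single effect on Z in the flask at 10 min: without it Z stands at 38.4% against 17.9%. The undoing of D into Z is a part of Tuesday's gain of 8.3 points; without that undoing, the same heating gives −8.6 points. The neighbour charged with 1.5 M of J has a budget of 22.2% and books 22.2%. There G, the limiting reagent, stands at 0.0183% of its charge, and Z at 4.78%.

The runs are simulated for substances that don't exist, noise included.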